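## Structural features

Pentabromopseudilin (13) consists of only two rings, a phenol (arene C1–C6, hydroxyl on C1) and a 1H-pyrrole (N1', C2'–C5'), joined by the single bond C6–C2' that lies ortho to the hydroxyl group. The arene carries bromine on C2 and C4, ortho and para to the oxygen, and the pyrrole carries bromine on every carbon not used for the biaryl bond (C3', C4', C5'). The molecule has no stereocentre, and the axis C6–C2', flanked by OH, H, NH and one bromine and ending in a five-membered ring, is not expected to be configurationally stable, so no stereochemical element has to be controlled. The fragile features are the five C–Br bonds (which rule out hydrogenolysis, zerovalent palladium, organolithium reagents and dissolving metals late in the route), the electron-rich N–H pyrrole (prone to acid-induced oligomerisation and oxidation until it carries deactivating groups) and the acidic phenol, which in free form next to a sulfonyl-bearing benzylic carbon would expel sulfinate. The real difficulty is therefore one of regiochemistry and timing: the biaryl bond must be made ortho to oxygen and five halogens must be placed on two rings while the pyrrole is handled in a tamed form. The key step exploits the division of the pyrrole into a C2'–N1'–C5' unit and a C3'–C4' unit: the former comes from an isocyanide whose α-carbon already carries the dibrominated aryl ring, the latter from an acrylate whose carboxyl group ends on C4', where it deactivates the ring and later gives way to bromine. In pyrrole nomenclature the cycloadduct is a 5-aryl-1H-pyrrole-3-carboxylate, which corresponds to aryl on C2' and ester on C4' in the target numbering; every structure in the plan was re-derived against this correspondence and no locant needed correction.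

## Logic of the disconnections

13 back to 12. The O–H bond of the phenol is replaced by O–CH3. A free phenol cannot be carried through the sulfone, isocyanide and alkoxide chemistry, so a mask is needed, and it must survive HCl-generating, dehydrating, strongly basic and brominating conditions. A methyl ether is the one common mask that does. Acetals and silyl ethers would be lost in the acidic amidoalkylation or the basic steps, a benzyl ether would call for hydrogenolysis that strips bromine, and an acyl or sulfonyl group on the ortho oxygen would invite transfer to the neighbouring benzylic carbanion. The demand on the forward step is a dealkylation that leaves five C–Br bonds and the N–H pyrrole alone, which points to a boron Lewis acid.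

12 back to 11. The three pyrrole C–Br bonds are cut: C3'–Br and C5'–Br back to C–H, and C4'–Br back to C–CO2H. This removes all pyrrole halogens at once and leaves a pyrrole that is stabilised by a carboxyl group. The forward step must deliver three electrophilic brominations on the pyrrole only, one of them as an ipso substitution with loss of CO2. The anisole ring, already dibrominated and with its free positions meta to the methoxy group, should stay untouched.

11 back to 10. The acid is traced to its methyl ester. The ester is what the ring-forming step needs as the activating group of the two-carbon partner, so this is a pure functional-group change. The forward hydrolysis must cope with a deactivated, vinylogous-carbamate ester without harming ether or halides.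

10 back to 7 and 8 (through 9). The bonds C2'–C3' and C4'–C5' are cut. This is the strategic simplification: the heterocycle disappears, and what remains is an α-aryl sulfonylmethyl isocyanide and a commodity acrylate. The forward step must form both bonds with one orientation and must aromatise by loss of sulfinate. The carbanion of 7 has to add to the acrylate faster than the acrylate consumes itself, so the anion is pre-formed and 8 is added slowly.

7 back to 6. The isocyanide carbon is reconnected to oxygen as an N-formyl group. Formamides are stable, crystalline precursors of isocyanides. The forward dehydration must be run cold because the product is thermally labile.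

6 back to 2, 3 and 4 (through 5). The benzylic C–N and C–S bonds are cut, which returns an aromatic aldehyde, an amide and a sulfinate. Three simple components replace a carbon bearing three different functional groups. The forward step is an equilibrium amidoalkylation that must be driven by removal of water and by crystallisation of the sulfone.

2 back to 1. The O–CH3 bond is cut to give a commercial salicylaldehyde that already holds both arene bromines in the right places (ortho and para to oxygen, meta to the formyl carbon that becomes C2'). No arene bromination has to be carried out at any stage. The forward alkylation is undemanding.

## Other disconnections considered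

Alternative 1: The cut runs through the phenol ring. Arene bonds C2–C3 and C1–C6 are taken apart, leaving the (3Z,5E)-dienyl diazoketone A1 with the pyrrole already present as an N-tosyl substituent at the diene terminus.
- Forward step: irradiation of A1 would expel dinitrogen. The dienyl group would migrate to the carbene carbon (Wolff rearrangement, bond C2–C3) to give dienylketene A2, which would close by 6π-electrocyclisation (bond C1–C6) and enolise to phenol A3.
- In its favour: the ortho relation between hydroxyl and pyrrole is fixed by the pericyclic mechanism and no metal is involved. Light should also interconvert the alkene isomers, so the Z geometry needed for closure should be less critical than it looks.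
- Against it here: the arene is the simple half of 13 and gains nothing from de novo construction. A1 is not commercial and would need several olefination steps plus a diazo-forming step with its hazards. A3 has no bromine, so detosylation to A4 and a fivefold bromination must follow.
- Comparison: on regiochemistry of the biaryl bond it is the equal of the chosen plan. On halogen placement it is also equal in outcome, because the hydroxyl directs to C2 and C4 and every pyrrole carbon is to be brominated, but it relies on directing effects where the chosen plan buys two bromines and marks a third. The photochemical cascade is mechanistically more delicate than an anionic annulation, and the step count should be higher than the seven of the chosen route.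

Alternative 2: The cut removes the arene C6–C2' bond and the arene C1–O bond together, giving an aryne precursor A5 and the cyclic nitrone A6.
- Forward step: fluoride-induced 1,2-elimination of A5 and capture of the resulting aryne by A6 in a [3+2] cycloaddition would give the benzo-fused isoxazolidine A7 as a racemate whose single stereocentre is irrelevant.
- Follow-up: base-induced N–O scission with loss of the benzylic hydrogen should give the cyclic imine A8, one dehydrogenation would lead to A4, and fivefold bromination to 13.
- In its favour: both ortho bonds are formed in one step from a commercial aryne precursor, and the sequence should be about five steps, which is better than the chosen plan on step economy.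
- Against it here: A6 is a labile nitrone that must be made fresh. The oxidation level of the five-membered ring is wrong by two stages. The dehydrogenation has to be done beside an electron-rich free phenol, and all five bromines again arrive at the end.
- Comparison: structurally it is the equal of the chosen plan on the ortho connectivity and better in convergence. Mechanistically the cycloaddition is as well understood as the annulation, but the redox adjustments that follow are the weak part. The chosen plan avoids any redox change and any late arene bromination at the cost of two extra steps.

Alternative 3: The cut removes N1'–C2' and N1'–C5', giving the 1,4-keto-aldehyde A9 and ammonia.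
- Forward step: Paal–Knorr condensation of A9 with a buffered ammonia source would close the pyrrole with loss of two molecules of water to give A10.
- Follow-up: exhaustive bromination would give 12 and ether cleavage 13. Alternatively the ether could be cleaved first to A4 and the phenol brominated.
- In its favour: the ring closure is among the most dependable in heterocyclic chemistry, and the overall sequence should be five or six steps. On robustness of the key step and on step economy it is the equal of the chosen plan or slightly better.
- Against it here: A9 is not commercial and needs two or three steps of enolate or umpolung chemistry. It is a self-condensing keto-aldehyde. The unsubstituted, acid-sensitive pyrrole A10 has to be isolated. The last two arene brominations must be forced onto a ring already attached to an electron-poor tribromopyrrole unless the order is changed.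
- Comparison: this route trusts innate ortho/para direction for the arene bromines, which is reliable, whereas the chosen plan fixes them by purchase and never exposes a bare pyrrole. The chosen plan pays for this with a longer preparation of its annulation partner.

Key step: step 4

Assumption: free p-toluenesulfinic acid does not keep, so it is taken to be liberated from 4 with aqueous HCl, extracted and used at once; this is treated as reagent preparation inside step 2.

## Route

Step 1
Reactants: 1 3,5-dibromosalicylaldehyde (3,5-dibromo-2-hydroxybenzaldehyde)
Product: 2 3,5-dibromo-2-methoxybenzaldehyde
Conditions: MeI, K2CO3, DMF, rt
Reagents that add atoms: iodomethane, CI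
Why: Williamson O-alkylation of a phenol made acidic by two bromines and the ortho formyl group; carbonate in a dipolar aprotic solvent should give the phenoxide cleanly, and the aldehyde and aryl bromides are inert.

Step 2
Reactants: 2 3,5-dibromo-2-methoxybenzaldehyde; 3 formamide; 4 sodium p-toluenesulfinate
Product: 6 racemic N-[(3,5-dibromo-2-methoxyphenyl)(tosyl)methyl]formamide, via bis-formamide aminal 5 (not isolated)
Conditions: HCONH2, TMSCl, MeCN/PhMe (1:1), 50 °C; then p-TolSO2H (from 4, aq HCl), 50 °C
Reagents that add atoms: none
Why: Three-component amidoalkylation (Mannich-type): TMSCl scavenges water and drives formation of 5, which ionises to an N-formyliminium ion that sulfinic acid captures at sulfur; the sulfone is expected to crystallise, which protects it from reversal. The new stereocentre forms without control and is removed in step 4.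

Step 3
Reactants: 6 racemic N-[(3,5-dibromo-2-methoxyphenyl)(tosyl)methyl]formamide
Product: 7 racemic (3,5-dibromo-2-methoxyphenyl)(tosyl)methyl isocyanide
Conditions: POCl3, Et3N, THF, −10 to 5 °C
Reagents that add atoms: none
Why: Dehydration of a formamide to an isocyanide by O-phosphorylation and amine-induced elimination; the cold, basic conditions and a work-up below 30 °C are chosen because α-sulfonyl benzyl isocyanides lose sulfinate on warming.

Step 4
Reactants: 7 racemic (3,5-dibromo-2-methoxyphenyl)(tosyl)methyl isocyanide; 8 methyl acrylate
Product: 10 methyl 5-(3,5-dibromo-2-methoxyphenyl)-1H-pyrrole-3-carboxylate, via tosylpyrroline ester 9 (not isolated)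
Conditions: KOt-Bu (1.5 equiv), THF, −40 °C; then 8 (slow addition), −40 °C to rt
Reagents that add atoms: none
Why: This is the van Leusen [3+2] pyrrole synthesis in its α-substituted isocyanide form. KOt-Bu removes the single proton of 7, which is acidified by the sulfonyl, isocyano and aryl groups, and the carbanion adds to the β-carbon of 8 (bond C2'–C3'). The ester enolate so formed attacks the terminal isocyanide carbon through its α-carbon in an anionic 5-endo-dig closure (bond C4'–C5'), and protonation of the imidoyl anion gives 9. Base-induced elimination of p-toluenesulfinate across C2'–C3', followed by a prototropic shift from C4' to nitrogen, aromatises the ring to 10. The two stereocentres of 9 form without control and are both erased on aromatisation, so none has to be set. The regiochemistry needed (aryl on C2', ester on C4') is secured by polarity alone, because the only nucleophilic carbon of 7 can bond only to the electrophilic β-carbon of 8. The chemoselectivity needed (ring closure ahead of chain growth of the acrylate) rests on the intramolecular closure outrunning a second conjugate addition and is helped by pre-forming the anion and adding 8 slowly in the cold; the aryl bromides and the methyl ether are inert to alkoxide at these temperatures.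

Step 5
Reactants: 10 methyl 5-(3,5-dibromo-2-methoxyphenyl)-1H-pyrrole-3-carboxylate
Product: 11 5-(3,5-dibromo-2-methoxyphenyl)-1H-pyrrole-3-carboxylic acid
Conditions: LiOH, THF/MeOH/H2O, 60 °C; then aq HCl, 0 °C
Reagents that add atoms: lithium hydroxide (supplies the carboxyl OH oxygen), [Li+].[OH-]
Why: Saponification by acyl–oxygen cleavage; the ester is a vinylogous carbamate and is further deactivated by N–H deprotonation, hence the heating, and cold, brief acidification should avoid premature decarboxylation.

Step 6
Reactants: 11 5-(3,5-dibromo-2-methoxyphenyl)-1H-pyrrole-3-carboxylic acid
Product: 12 2,3,4-tribromo-5-(3,5-dibromo-2-methoxyphenyl)-1H-pyrrole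
Conditions: NBS (3.1 equiv), DMF, 0 °C to rt, dark; aq Na2S2O3
Reagents that add atoms: N-bromosuccinimide, O=C1CCC(=O)N1Br
Why: Electrophilic substitution on the π-excessive pyrrole at the C5' and C3' C–H positions, plus ipso attack at C4' with loss of CO2 (halodecarboxylation of an electron-rich heteroaryl acid, a Hunsdiecker-type ipso substitution), puts bromine exactly where the carboxyl stood. The anisole ring is deactivated by two bromines, its free positions are meta to the methoxy group, and the reductive work-up removes any N–Br.

Step 7
Reactants: 12 2,3,4-tribromo-5-(3,5-dibromo-2-methoxyphenyl)-1H-pyrrole
Product: 13 pentabromopseudilin, 2,4-dibromo-6-(3,4,5-tribromo-1H-pyrrol-2-yl)phenol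
Conditions: BBr3, CH2Cl2, −78 °C to rt; then H2O
Reagents that add atoms: none
Why: Lewis-acid cleavage of an aryl methyl ether: boron coordinates the ether oxygen, bromide attacks the methyl carbon (SN2) and hydrolysis of the aryloxyborane frees the phenol. The fully substituted pyrrole and the C–Br bonds offer no competing site, and the twisted, di-ortho-substituted ether should be cleaved readily.

## Compound list

1 | 3,5-dibromosalicylaldehyde (3,5-dibromo-2-hydroxybenzaldehyde) | O=Cc1cc(Br)cc(Br)c1O | starting material
2 | 3,5-dibromo-2-methoxybenzaldehyde | COc1c(Br)cc(Br)cc1C=O | intermediate
3 | formamide | NC=O | starting material
4 | sodium p-toluenesulfinate | Cc1ccc(S(=O)[O-])cc1.[Na+] | starting material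
5 | N,N'-[(3,5-dibromo-2-methoxyphenyl)methanediyl]diformamide | O=CNC(NC=O)c1cc(Br)cc(Br)c1OC | intermediate (not isolated)
6 | racemic N-[(3,5-dibromo-2-methoxyphenyl)(tosyl)methyl]formamide | O=CNC(c1cc(Br)cc(Br)c1OC)S(=O)(=O)c1ccc(C)cc1 | intermediate
7 | racemic (3,5-dibromo-2-methoxyphenyl)(tosyl)methyl isocyanide | [C-]#[N+]C(c1cc(Br)cc(Br)c1OC)S(=O)(=O)c1ccc(C)cc1 | intermediate
8 | methyl acrylate | C=CC(=O)OC | starting material
9 | methyl 2-(3,5-dibromo-2-methoxyphenyl)-2-tosyl-3,4-dihydro-2H-pyrrole-4-carboxylate (racemic mixture of diastereomers) | COC(=O)C1CC(c2cc(Br)cc(Br)c2OC)(S(=O)(=O)c2ccc(C)cc2)N=C1 | intermediate (not isolated)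
10 | methyl 5-(3,5-dibromo-2-methoxyphenyl)-1H-pyrrole-3-carboxylate | COC(=O)c1c[nH]c(-c2cc(Br)cc(Br)c2OC)c1 | intermediate
11 | 5-(3,5-dibromo-2-methoxyphenyl)-1H-pyrrole-3-carboxylic acid | OC(=O)c1c[nH]c(-c2cc(Br)cc(Br)c2OC)c1 | intermediate
12 | 2,3,4-tribromo-5-(3,5-dibromo-2-methoxyphenyl)-1H-pyrrole | COc1c(Br)cc(Br)cc1-c1[nH]c(Br)c(Br)c1Br | intermediate
13 | pentabromopseudilin, 2,4-dibromo-6-(3,4,5-tribromo-1H-pyrrol-2-yl)phenol | Oc1c(Br)cc(Br)cc1-c1[nH]c(Br)c(Br)c1Br | target

## Step count and least certain steps

Total step count: 7. Longest linear sequence: 7 steps (1 to 13); 3, 4 and 8 enter as single building blocks.

Step 4 (key step). The most likely failure is that the tertiary, triply stabilised carbanion adds too slowly, so that alkoxide-initiated chain growth of the acrylate or thermal breakdown of the isocyanide anion outruns ring formation. The fallback sets out from 7 and keeps the isocyanide but changes the two-carbon partner to one that cannot propagate an anionic chain. Annulation of 7 with dimethyl fumarate under the same base should give dimethyl 2-(3,5-dibromo-2-methoxyphenyl)-1H-pyrrole-3,4-dicarboxylate F1. Saponification with LiOH would give 2-(3,5-dibromo-2-methoxyphenyl)-1H-pyrrole-3,4-dicarboxylic acid F2. Three equivalents of NBS would then brominate C5' and replace both carboxyl groups by ipso bromodecarboxylation, so that the sequence comes back to the route at 12.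

Step 2. The most likely failure is incomplete capture of the N-formyliminium ion at a benzylic carbon flanked by the ortho methoxy group, with reversal of the amidoalkylation equilibrium and return of aldehyde on work-up. The fallback sets out from 2 and separates the two bond formations by benzotriazole-mediated amidoalkylation. Condensation of 2 with formamide and 1H-benzotriazole under azeotropic removal of water should give the crystalline adduct racemic N-[(1H-benzotriazol-1-yl)(3,5-dibromo-2-methoxyphenyl)methyl]formamide F3. Exchange of the benzotriazolyl group for sulfinate with 4, assisted by mild acid or ZnBr2, would return to the route at 6.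

Step 6. The most likely failure is that ipso attack at C4' stalls once both neighbouring carbons carry bromine, or that N-bromination and oxidative oligomerisation of the pyrrole compete. The fallback sets out from 11 and separates loss of the carboxyl group from halogenation. Thermal protodecarboxylation of 11 in hot 2-aminoethanol should give 2-(3,5-dibromo-2-methoxyphenyl)-1H-pyrrole F4. Ordinary C–H bromination of F4 with three equivalents of NBS in THF at low temperature comes back to the route at 12.

Step 7. The most likely failure is acid-induced loss or migration of pyrrole bromine during the Lewis-acid treatment and quench, or incomplete ether cleavage because boron is tied up at the pyrrole nitrogen. The fallback sets out from 11 and moves the ether cleavage ahead of the bromination, while the pyrrole still carries the stabilising carboxyl group and no halogen. BBr3 on 11 should give 5-(3,5-dibromo-2-hydroxyphenyl)-1H-pyrrole-3-carboxylic acid F5. Three equivalents of NBS would then effect the two C–H brominations and the ipso bromodecarboxylation on the free phenol, whose own ring has no open ortho or para position, and the sequence rejoins the route at 13.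

## Further compounds

F1 | step 4 | dimethyl 2-(3,5-dibromo-2-methoxyphenyl)-1H-pyrrole-3,4-dicarboxylate | COC(=O)c1c[nH]c(-c2cc(Br)cc(Br)c2OC)c1C(=O)OC
F2 | step 4 | 2-(3,5-dibromo-2-methoxyphenyl)-1H-pyrrole-3,4-dicarboxylic acid | OC(=O)c1c[nH]c(-c2cc(Br)cc(Br)c2OC)c1C(=O)O
F3 | step 2 | racemic N-[(1H-benzotriazol-1-yl)(3,5-dibromo-2-methoxyphenyl)methyl]formamide | O=CNC(c1cc(Br)cc(Br)c1OC)n1nnc2ccccc21
F4 | step 6 | 2-(3,5-dibromo-2-methoxyphenyl)-1H-pyrrole | COc1c(Br)cc(Br)cc1-c1ccc[nH]1
F5 | step 7 | 5-(3,5-dibromo-2-hydroxyphenyl)-1H-pyrrole-3-carboxylic acid | OC(=O)c1c[nH]c(-c2cc(Br)cc(Br)c2O)c1
A1 | alternative 1 | (3Z,5E)-1-diazo-6-(1-tosyl-1H-pyrrol-2-yl)hexa-3,5-dien-2-one | [N-]=[N+]=CC(=O)/C=C\C=C\c1cccn1S(=O)(=O)c1ccc(C)cc1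
A2 | alternative 1 | (3Z,5E)-6-(1-tosyl-1H-pyrrol-2-yl)hexa-1,3,5-trien-1-one (dienylketene) | O=C=C/C=C\C=C\c1cccn1S(=O)(=O)c1ccc(C)cc1
A3 | alternative 1 | 2-(1-tosyl-1H-pyrrol-2-yl)phenol | Oc1ccccc1-c1cccn1S(=O)(=O)c1ccc(C)cc1
A4 | alternative 1 | 2-(1H-pyrrol-2-yl)phenol | Oc1ccccc1-c1ccc[nH]1
A5 | alternative 2 | 2-(trimethylsilyl)phenyl trifluoromethanesulfonate | C[Si](C)(C)c1ccccc1OS(=O)(=O)C(F)(F)F
A6 | alternative 2 | 1-pyrroline N-oxide (3,4-dihydro-2H-pyrrole 1-oxide) | [O-][N+]1=CCCC1
A7 | alternative 2 | racemic 1,2,3,9b-tetrahydrobenzo[d]pyrrolo[1,2-b]isoxazole | C1CC2c3ccccc3ON2C1
A8 | alternative 2 | 2-(3,4-dihydro-2H-pyrrol-5-yl)phenol | Oc1ccccc1C1=NCCC1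
A9 | alternative 3 | 4-(2-methoxyphenyl)-4-oxobutanal | COc1ccccc1C(=O)CCC=O
A10 | alternative 3 | 2-(2-methoxyphenyl)-1H-pyrrole | COc1ccccc1-c1ccc[nH]1
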